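The C9 carbinol (chain numbered from the ketone carbon C1 to C18) sits between the C8 methylene, which bears the Z C6=C7 alkene, and the E C10=C11 alkene of the triene. This C8–C9 unit is mapped onto a vinyl group on boron. The route rests on the C7–C8 bond: a Pd-catalysed enantioselective conjunctive cross-coupling joins a Z-alkenyl bromide carrying the silyl-protected acylphloroglucinol ring (C1–C7) to a lithium vinyl(trienyl)boronate (C8–C18). One operation forms C7–C8, shifts the trienyl group from boron to C9 (forming C9–C10), and sets C9 as a C–B centre that is oxidised to the 9R alcohol. The benzene ring is a spectator.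

Key step: step 8

Remark on stereochemistry: C9 is R (O > C10 > C8 > H); the boronate that precedes it is also R, and oxidation proceeds with retention. The MandyPhos enantiomer is chosen to give this sense and is written here as (Sp,Sp). The assignment rests on analogy and would be confirmed by Mosher analysis.

Assumption: (E)-3-boronoacrolein pinacolate (11), tetravinylstannane and (bromomethyl)triphenylphosphonium bromide are taken as commercially available.

Step 1
Reactants: 1 phloroglucinol; 2 hept-6-enoic acid
Product: 4 1-(2,4,6-trihydroxyphenyl)hept-6-en-1-one, via hept-6-enoyl chloride 3 (not isolated)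
Conditions: 2, (COCl)2, cat. DMF, CH2Cl2, 0 °C to rt; concentrate; then 1 (excess), AlCl3, PhNO2/CH2Cl2, 0 °C to rt; aq. HCl work-up
Reagents that add atoms: none
Why: Friedel–Crafts acylation, in which the acylium ion from 3 attacks the symmetrical, strongly activated ring of 1 once at carbon and the new ketone deactivates the ring towards a second acylation; no stereocentre is formed.

Step 2
Reactants: 4 1-(2,4,6-trihydroxyphenyl)hept-6-en-1-one
Product: 5 1-[2,4,6-tris(tert-butyldimethylsilyloxy)phenyl]hept-6-en-1-one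
Conditions: TBSCl, imidazole, cat. DMAP, DMF, rt to 40 °C
Reagents that add atoms: tert-butyldimethylsilyl chloride, CC(C)(C)[Si](C)(C)Cl
Why: Silyl ether formation with imidazole-activated TBSCl should cap all three phenols, including the two hydrogen-bonded to the ketone, and so remove the acidic protons before the ylide and boronate steps.

Step 3
Reactants: 5 1-[2,4,6-tris(tert-butyldimethylsilyloxy)phenyl]hept-6-en-1-one
Product: 6 6-oxo-6-[2,4,6-tris(tert-butyldimethylsilyloxy)phenyl]hexanal
Conditions: OsO4 (cat.), NaIO4, 2,6-lutidine, dioxane/H2O, rt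
Reagents that add atoms: osmium tetroxide (catalytic, delivers the oxygen), O=[Os](=O)(=O)=O; sodium periodate (stoichiometric oxygen source), [Na+].[O-][I](=O)(=O)=O
Why: Lemieux–Johnson oxidative cleavage, in which OsO4 dihydroxylates the only alkene and periodate cleaves the diol to the C6 aldehyde, while the aryl silyl ethers and the hindered ketone are inert at near-neutral pH.

Step 4
Reactants: 6 6-oxo-6-[2,4,6-tris(tert-butyldimethylsilyloxy)phenyl]hexanal
Product: 7 (Z)-7-bromo-1-[2,4,6-tris(tert-butyldimethylsilyloxy)phenyl]hept-6-en-1-one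
Conditions: BrCH2PPh3Br, KOtBu, THF, −78 °C; then 6, −78 °C to rt
Reagents that add atoms: (bromomethyl)triphenylphosphonium bromide, BrC[P+](c1ccccc1)(c1ccccc1)c1ccccc1.[Br-]
Why: Wittig olefination with the bromomethylene ylide under kinetic low-temperature control should give the Z-1-bromoalkene through the cis-oxaphosphetane, and the doubly ortho-substituted aryl ketone is too hindered to compete with the aldehyde.

Step 5
Reactants: 8 (Z)-hex-3-en-1-ol
Product: 9 (Z)-1-iodohex-3-ene
Conditions: I2, PPh3, imidazole, CH2Cl2, 0 °C to rt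
Reagents that add atoms: iodine, II
Why: Appel-type iodination (Garegg–Samuelsson conditions) displaces the primary alcohol through its alkoxyphosphonium salt without touching the Z-alkene.

Step 6
Reactants: 9 (Z)-1-iodohex-3-ene
Product: 10 [(Z)-hex-3-en-1-yl]triphenylphosphonium iodide
Conditions: PPh3, MeCN, reflux, dark
Reagents that add atoms: triphenylphosphine, c1ccc(cc1)P(c1ccccc1)c1ccccc1
Why: SN2 quaternisation of triphenylphosphine by the primary iodide gives the Wittig salt and leaves the Z-alkene unchanged.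

Step 7
Reactants: 10 [(Z)-hex-3-en-1-yl]triphenylphosphonium iodide; 11 (E)-3-(4,4,5,5-tetramethyl-1,3,2-dioxaborolan-2-yl)prop-2-enal
Product: 13 2-[(1E,3Z,6Z)-nona-1,3,6-trien-1-yl]-4,4,5,5-tetramethyl-1,3,2-dioxaborolane, via (Z)-hex-3-enylidene(triphenyl)phosphorane 12 (not isolated)
Conditions: NaHMDS, THF, −78 °C; then 11, −78 °C to 0 °C
Reagents that add atoms: none
Why: Wittig olefination in which the non-stabilised ylide 12, generated with a lithium-free base, adds to the aldehyde of 11 under kinetic control to form C12=C13 as the Z-alkene, while the E-alkenylboronate C10=C11 is carried through unchanged.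

Step 8
Reactants: 13 2-[(1E,3Z,6Z)-nona-1,3,6-trien-1-yl]-4,4,5,5-tetramethyl-1,3,2-dioxaborolane; 7 (Z)-7-bromo-1-[2,4,6-tris(tert-butyldimethylsilyloxy)phenyl]hept-6-en-1-one
Product: 16 (R,6Z,10E,12Z,15Z)-9-hydroxy-1-[2,4,6-tris(tert-butyldimethylsilyloxy)phenyl]octadeca-6,10,12,15-tetraen-1-one, via lithium vinyl(trienyl)pinacolatoborate 14 (not isolated), via allylic C9 pinacol boronate 15 (not isolated)
Conditions: 13, vinyllithium (1.0 equiv, halide-free, from tetravinylstannane/n-BuLi), Et2O/THF, 0 °C to rt; then 7, Pd(OAc)2 (cat.), (Sp,Sp)-MandyPhos (cat.), KOTf, THF, 60 °C; then 30% H2O2, pH 7 phosphate buffer, THF, 0 °C to rt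
Reagents that add atoms: vinyllithium (made in the flask from tetravinylstannane, C=C[Sn](C=C)(C=C)C=C, and n-BuLi), [Li]C=C; hydrogen peroxide, OO
Why: Vinyllithium adds to boron of 13 to give the bis(alkenyl) ate complex 14; Pd(0)–MandyPhos inserts into the C–Br bond of 7 with retention of the Z geometry, KOTf removes bromide, and the cationic alkenyl-Pd(II) binds the unsubstituted boron-bound vinyl group, which triggers a 1,2-metallate shift of the trienyl group from boron to C9 anti to palladium as the Pd–C8 bond forms, after which reductive elimination makes the C7–C8 bond. The closest known reaction type is the Pd-catalysed enantioselective conjunctive cross-coupling of vinylboron ate complexes, including bis(alkenyl)borates with an alkenyl migrating group and C(sp2) halides in the presence of triflate salts. No ring is closed. The C9 stereocentre is set by the chiral bisphosphine, which selects the enantiotopic face of the vinyl group; the migrating trienyl group keeps its 10E,12Z,15Z geometry, and buffered H2O2 then replaces boron by oxygen with retention and without allylic transposition to give the 9R alcohol. The step needs π-activation of the vinyl group over the substituted C10=C11 alkene, secured by the steric difference between the two boron-bound alkenes, and metallate shift over direct Suzuki transmetalation, secured by the wide-bite-angle ligand on halide-free cationic palladium. The ate complex is not basic or nucleophilic enough to attack the hindered aryl ketone or the silyl ethers, and the neutral oxidation avoids desilylation and Dakin cleavage of the electron-rich aryl ketone.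

Step 9
Reactants: 16 (R,6Z,10E,12Z,15Z)-9-hydroxy-1-[2,4,6-tris(tert-butyldimethylsilyloxy)phenyl]octadeca-6,10,12,15-tetraen-1-one
Product: 17 (R,6Z,10E,12Z,15Z)-9-hydroxy-1-(2,4,6-trihydroxyphenyl)octadeca-6,10,12,15-tetraen-1-one
Conditions: TBAF/AcOH (1:1), THF, 0 °C
Reagents that add atoms: none
Why: Fluoride-mediated desilylation cleaves the three aryl silyl ethers quickly under buffered conditions that should leave the acid-sensitive dienylic alcohol, the Z-alkenes and the C9 configuration untouched.

Compound list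

1 | phloroglucinol (benzene-1,3,5-triol) | Oc1cc(O)cc(O)c1 | starting material
2 | hept-6-enoic acid | C=CCCCCC(=O)O | starting material
3 | hept-6-enoyl chloride | C=CCCCCC(=O)Cl | intermediate
4 | 1-(2,4,6-trihydroxyphenyl)hept-6-en-1-one | C=CCCCCC(=O)c1c(O)cc(O)cc1O | intermediate
5 | 1-[2,4,6-tris(tert-butyldimethylsilyloxy)phenyl]hept-6-en-1-one | C=CCCCCC(=O)c1c(O[Si](C)(C)C(C)(C)C)cc(O[Si](C)(C)C(C)(C)C)cc1O[Si](C)(C)C(C)(C)C | intermediate
6 | 6-oxo-6-[2,4,6-tris(tert-butyldimethylsilyloxy)phenyl]hexanal | O=CCCCCC(=O)c1c(O[Si](C)(C)C(C)(C)C)cc(O[Si](C)(C)C(C)(C)C)cc1O[Si](C)(C)C(C)(C)C | intermediate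
7 | (Z)-7-bromo-1-[2,4,6-tris(tert-butyldimethylsilyloxy)phenyl]hept-6-en-1-one | Br/C=C\CCCCC(=O)c1c(O[Si](C)(C)C(C)(C)C)cc(O[Si](C)(C)C(C)(C)C)cc1O[Si](C)(C)C(C)(C)C | intermediate
8 | (Z)-hex-3-en-1-ol | CC/C=C\CCO | starting material
9 | (Z)-1-iodohex-3-ene | CC/C=C\CCI | intermediate
10 | [(Z)-hex-3-en-1-yl]triphenylphosphonium iodide | CC/C=C\CC[P+](c1ccccc1)(c1ccccc1)c1ccccc1.[I-] | intermediate
11 | (E)-3-(4,4,5,5-tetramethyl-1,3,2-dioxaborolan-2-yl)prop-2-enal (3-boronoacrolein pinacolate) | O=C/C=C/B1OC(C)(C)C(C)(C)O1 | starting material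
12 | (Z)-hex-3-enylidene(triphenyl)phosphorane | CC/C=C\CC=P(c1ccccc1)(c1ccccc1)c1ccccc1 | intermediate
13 | 2-[(1E,3Z,6Z)-nona-1,3,6-trien-1-yl]-4,4,5,5-tetramethyl-1,3,2-dioxaborolane | CC/C=C\C/C=C\C=C\B1OC(C)(C)C(C)(C)O1 | intermediate
14 | lithium [(1E,3Z,6Z)-nona-1,3,6-trien-1-yl](vinyl)(pinacolato)borate | [Li+].CC/C=C\C/C=C\C=C\[B-]1(C=C)OC(C)(C)C(C)(C)O1 | intermediate
15 | (R,6Z,10E,12Z,15Z)-9-(4,4,5,5-tetramethyl-1,3,2-dioxaborolan-2-yl)-1-[2,4,6-tris(tert-butyldimethylsilyloxy)phenyl]octadeca-6,10,12,15-tetraen-1-one | CC/C=C\C/C=C\C=C\[C@H](B1OC(C)(C)C(C)(C)O1)C/C=C\CCCCC(=O)c1c(O[Si](C)(C)C(C)(C)C)cc(O[Si](C)(C)C(C)(C)C)cc1O[Si](C)(C)C(C)(C)C | intermediate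
16 | (R,6Z,10E,12Z,15Z)-9-hydroxy-1-[2,4,6-tris(tert-butyldimethylsilyloxy)phenyl]octadeca-6,10,12,15-tetraen-1-one | CC/C=C\C/C=C\C=C\[C@H](O)C/C=C\CCCCC(=O)c1c(O[Si](C)(C)C(C)(C)C)cc(O[Si](C)(C)C(C)(C)C)cc1O[Si](C)(C)C(C)(C)C | intermediate
17 | (R,6Z,10E,12Z,15Z)-9-hydroxy-1-(2,4,6-trihydroxyphenyl)octadeca-6,10,12,15-tetraen-1-one | CC/C=C\C/C=C\C=C\[C@H](O)C/C=C\CCCCC(=O)c1c(O)cc(O)cc1O | target

Total step count: 9. Longest linear sequence: 6 steps (steps 1, 2, 3, 4, 8, 9); the boronate branch (steps 5, 6, 7) joins at step 8.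

Steps most likely to fail

Step 8. Palladium may engage the boron-bound C10=C11 alkene or the distal diene of the trienyl group instead of the vinyl group. Direct Suzuki transmetalation may also outrun the metallate shift, and facial control at C9 may be incomplete with a conjugated migrating group. The fallback makes the union stepwise; it sets out from 7 and 13 and comes back at 16. Negishi coupling of 7 with the Reformatsky reagent of ethyl bromoacetate (BrZnCH2CO2Et, Pd(dba)2/Q-Phos, THF, rt) should form the same C7–C8 bond with retention of the Z geometry. This gives ethyl (Z)-9-oxo-9-[2,4,6-tris(tert-butyldimethylsilyloxy)phenyl]non-3-enoate F1. DIBAL-H at −78 °C should reduce the ester rather than the doubly ortho-shielded ketone, giving (Z)-9-oxo-9-[2,4,6-tris(tert-butyldimethylsilyloxy)phenyl]non-3-enal F2, which is used at once. Boronate 13 is converted by NaOH/I2 (iododeboronation with retention) into (1E,3Z,6Z)-1-iodonona-1,3,6-triene F3. A catalytic asymmetric Nozaki–Hiyama–Kishi coupling of F3 with F2 (CrCl2, NiCl2, chiral sulfonamide ligand, Mn, Cp2ZrCl2) then forms C9–C10, sets 9R under ligand control and gives 16.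

Step 7. The ylide may bind to boron instead of adding to the aldehyde, and the Z-selectivity at C12=C13 may erode through equilibration of the betaine-type adducts. The fallback sets out from 10 and comes back at 13. Ylide 12 is condensed with 3-(trimethylsilyl)propynal (NaHMDS, THF, −78 °C) to give trimethyl[(3Z,6Z)-nona-3,6-dien-1-yn-1-yl]silane F4. K2CO3/MeOH removes the silyl group to give (3Z,6Z)-nona-3,6-dien-1-yne F5. Zirconocene-catalysed syn-hydroboration with pinacolborane (cat. Cp2Zr(H)Cl, Et3N, 60 °C) places boron on the terminal carbon with E geometry and gives 13.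

Step 1. AlCl3 and HCl may protonate the terminal alkene, leading to hydrochlorination, cationic alkylation of the ring or oligomerisation, and the ring may be acylated twice. The fallback avoids an alkene in the Lewis-acid step; it sets out from 1 and comes back at 6. Friedel–Crafts acylation of 1 with 6-bromohexanoyl chloride (AlCl3, PhNO2/CH2Cl2) gives 6-bromo-1-(2,4,6-trihydroxyphenyl)hexan-1-one F6. Silylation (TBSCl, imidazole, DMF) gives 6-bromo-1-[2,4,6-tris(tert-butyldimethylsilyloxy)phenyl]hexan-1-one F7. Ganem oxidation of the primary bromide (anhydrous Me3NO, DMSO, rt) gives aldehyde 6.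

Further compounds

F1 | step 8 | ethyl (Z)-9-oxo-9-[2,4,6-tris(tert-butyldimethylsilyloxy)phenyl]non-3-enoate | CCOC(=O)C/C=C\CCCCC(=O)c1c(O[Si](C)(C)C(C)(C)C)cc(O[Si](C)(C)C(C)(C)C)cc1O[Si](C)(C)C(C)(C)C
F2 | step 8 | (Z)-9-oxo-9-[2,4,6-tris(tert-butyldimethylsilyloxy)phenyl]non-3-enal | O=CC/C=C\CCCCC(=O)c1c(O[Si](C)(C)C(C)(C)C)cc(O[Si](C)(C)C(C)(C)C)cc1O[Si](C)(C)C(C)(C)C
F3 | step 8 | (1E,3Z,6Z)-1-iodonona-1,3,6-triene | CC/C=C\C/C=C\C=C\I
F4 | step 7 | trimethyl[(3Z,6Z)-nona-3,6-dien-1-yn-1-yl]silane | CC/C=C\C/C=C\C#C[Si](C)(C)C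
F5 | step 7 | (3Z,6Z)-nona-3,6-dien-1-yne | CC/C=C\C/C=C\C#C
F6 | step 1 | 6-bromo-1-(2,4,6-trihydroxyphenyl)hexan-1-one | BrCCCCCC(=O)c1c(O)cc(O)cc1O
F7 | step 1 | 6-bromo-1-[2,4,6-tris(tert-butyldimethylsilyloxy)phenyl]hexan-1-one | BrCCCCCC(=O)c1c(O[Si](C)(C)C(C)(C)C)cc(O[Si](C)(C)C(C)(C)C)cc1O[Si](C)(C)C(C)(C)C
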